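**Plan**

- Retrosynthetic cuts: the veratrate C–O bond; C4–isopropyl; C1–CH3; the C2–C3 bond of five-membered ring A (back to a propargylic pivalate); C5–ethynyl; C8=C9 of seven-membered ring B (metathesis); the C5–C1 acyl bond (Weinreb ketone synthesis); C6–C7 (glyoxylate–ene).
- Forward order: open chain, then ring B by ring-closing metathesis, then ring A by a gold-catalysed Rautenstrauch rearrangement, then angular methyl, isopropyl carbinol and ester.
- Enabling feature: in ring A only C4 carries a heteroatom, C2 and C3 are unsubstituted CH2 groups, and C1/C5 are the ring-fusion atoms. Ring A is therefore a latent ring-fused cyclopent-2-enone (C4=O, C5=C1), the product type of a 1-ethynyl-2-methylidene carbinol ester C3≡C4–C5(OPiv)–C1=C2 when C3 and C2 are joined.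
- Stereochemistry: C6 from a catalytic asymmetric glyoxylate–ene reaction; C1 by cuprate addition anti to the C6 silyloxy group; C5 by equilibration to the trans-fused ketone; C4 by organocerium attack anti to the angular methyl.

Key step: step 8

Remark: atom numbers follow the daucane skeleton. C1 is the methyl-bearing ring-fusion carbon, C2 and C3 the CH2 groups of ring A, C4 the isopropyl carbinol carbon, C5 the ring-fusion CH, C6 the ester-bearing carbon, C7 a CH2, C8 the methyl-bearing alkene carbon, C9 the alkene CH, C10 a CH2.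
Remark: 2-bromopenta-1,4-diene is assumed not to be purchasable and is made in step 4; ethyl glyoxylate is used freshly distilled.

**Step 1**
Reactants: 1 ethyl glyoxylate; 2 isobutene
Product: 3 ethyl (2S)-2-hydroxy-4-methylpent-4-enoate
Conditions: [Cu((S,S)-tBu-box)](SbF6)2 (2 mol%; tBu-box = 2,2'-(propane-2,2-diyl)bis[(4S)-4-tert-butyl-4,5-dihydrooxazole]), CH2Cl2, 0 °C → rt
Reagents that add atoms: none
Why: Catalytic asymmetric carbonyl–ene reaction in which the glyoxylate, chelated to the C2-symmetric divalent copper bis(oxazoline) complex, is attacked on its si face by isobutene, which should give the (S)-carbinol that becomes C6.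

**Step 2**
Reactants: 3 ethyl (2S)-2-hydroxy-4-methylpent-4-enoate
Product: 4 ethyl (2S)-2-[(tert-butyldimethylsilyl)oxy]-4-methylpent-4-enoate
Conditions: TBSCl, imidazole, DMF, rt
Reagents that add atoms: tert-butyldimethylsilyl chloride, CC(C)(C)[Si](C)(C)Cl
Why: Standard imidazole-mediated silylation of a secondary alcohol, which does not touch the stereocentre and installs the bulky group later used for facial control.

**Step 3**
Reactants: 4 ethyl (2S)-2-[(tert-butyldimethylsilyl)oxy]-4-methylpent-4-enoate
Product: 5 (2S)-2-[(tert-butyldimethylsilyl)oxy]-N-methoxy-N,4-dimethylpent-4-enamide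
Conditions: MeNH(OMe)·HCl, iPrMgCl, THF, −20 → 0 °C
Reagents that add atoms: N,O-dimethylhydroxylamine hydrochloride, CNOC.Cl
Why: Direct aminolysis of the ester by the chloromagnesium amide (Weinreb amide formation) should proceed at low temperature without epimerising the α-silyloxy centre.

**Step 4**
Reactants: 6 2,3-dibromopropene
Product: 7 2-bromopenta-1,4-diene
Conditions: CH2=CHMgBr, CuI (5 mol%), THF, 0 °C → rt
Reagents that add atoms: vinylmagnesium bromide, C=C[Mg]Br
Why: Copper-catalysed allylic substitution of the allylic bromide by the vinyl Grignard reagent, in which direct and allylic-transposed attack give the same product and the vinylic C–Br bond is left intact.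

**Step 5**
Reactants: 7 2-bromopenta-1,4-diene; 5 (2S)-2-[(tert-butyldimethylsilyl)oxy]-N-methoxy-N,4-dimethylpent-4-enamide
Product: 9 (4S)-4-[(tert-butyldimethylsilyl)oxy]-2-methyl-6-methylidenenona-1,8-dien-5-one, via penta-1,4-dien-2-ylmagnesium bromide 8 (not isolated)
Conditions: Mg turnings, THF, rt → 40 °C; then 5, THF, −20 → 0 °C; cold aqueous work-up
Reagents that add atoms: none
Why: Weinreb ketone synthesis, in which the chelated tetrahedral magnesium adduct prevents over-addition and releases the α-substituted enone only on work-up, with the C6 centre untouched.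

**Step 6**
Reactants: 9 (4S)-4-[(tert-butyldimethylsilyl)oxy]-2-methyl-6-methylidenenona-1,8-dien-5-one
Product: 10 (7S)-7-[(tert-butyldimethylsilyl)oxy]-5-methyl-2-methylidenecyclohept-4-en-1-one
Conditions: second-generation Grubbs catalyst RuCl2(=CHPh)(PCy3)(H2IMes) (5 mol%), 1,4-benzoquinone (10 mol%), CH2Cl2 (5 mM), 40 °C; product used directly
Reagents that add atoms: none
Why: Ring-closing metathesis between the allyl and methallyl groups closes ring B with the trisubstituted C8=C9 bond, while the electron-poor 1,1-disubstituted enone methylene stays a bystander and benzoquinone suppresses ruthenium hydride isomerisation.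

**Step 7**
Reactants: 10 (7S)-7-[(tert-butyldimethylsilyl)oxy]-5-methyl-2-methylidenecyclohept-4-en-1-one
Product: 12 (7S)-7-[(tert-butyldimethylsilyl)oxy]-1-ethynyl-5-methyl-2-methylidenecyclohept-4-en-1-yl 2,2-dimethylpropanoate (both C1 epimers), via bromomagnesium ethynylcarbinolate 11 (not isolated)
Conditions: HC≡CMgBr, THF, −78 → 0 °C; then PivCl, DMAP (cat.), 0 °C → rt
Reagents that add atoms: ethynylmagnesium bromide, C#C[Mg]Br; pivaloyl chloride, CC(C)(C)C(=O)Cl
Why: Alkynyl Grignard reagents add 1,2 to enones and the resulting tertiary alkoxide is acylated in the flask; the new carbinol centre (C5) needs no control because it becomes sp2 in step 8.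

**Step 8**
Reactants: 12 (7S)-7-[(tert-butyldimethylsilyl)oxy]-1-ethynyl-5-methyl-2-methylidenecyclohept-4-en-1-yl 2,2-dimethylpropanoate
Product: 14 (8S)-8-[(tert-butyldimethylsilyl)oxy]-6-methyl-3,4,7,8-tetrahydroazulen-1(2H)-one, via cyclopentadienyl pivalate 13 (not isolated)
Conditions: Ph3PAuCl (5 mol%), AgSbF6 (5 mol%), MeCN, H2O (2 equiv), −20 °C → rt
Reagents that add atoms: none
Why: The cationic monovalent gold complex activates the terminal alkyne, the pivalate carbonyl oxygen attacks C4 and a 1,2-acyloxy shift gives a gold-bound 2-acyloxypentadienyl cation C3–C4(OPiv)–C5–C1–C2, whose 4π conrotatory electrocyclisation joins the former alkyne CH (C3) to the former methylidene carbon (C2); loss of gold gives dienyl pivalate 13, which water hydrolyses to the conjugated enone. The closest known reaction type is the Rautenstrauch rearrangement of 1-ethynyl-2-propenyl esters to cyclopent-2-enones, including tertiary esters that give 2,3-disubstituted cyclopentenones. Ring A is closed by a Nazarov-type electrocyclisation (formally 5-endo at both π termini). No stereocentre is created: both C5 epimers of 12 converge because C5 becomes sp2, and C6 is not involved. The step needs the 1,2-shift to beat the 1,3-shift, which the terminal alkyne secures, and closure onto C1=C2 and not onto C8=C9, which is secured because C1=C2 is held s-cis next to C5 on ring B while the ring alkene would have to react across the ring. The ketone oxygen at C4 comes from the pivalate, so the oxidation level needed for the isopropyl carbinol is installed in the same event.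

**Step 9**
Reactants: 14 (8S)-8-[(tert-butyldimethylsilyl)oxy]-6-methyl-3,4,7,8-tetrahydroazulen-1(2H)-one
Product: 16 (3aR,8S,8aS)-8-[(tert-butyldimethylsilyl)oxy]-3a,6-dimethyl-3,3a,4,7,8,8a-hexahydroazulen-1(2H)-one, via trimethylsilyl enol ether 15 (not isolated)
Conditions: Me2CuLi (from MeLi and CuI), TMSCl, Et2O–THF, −78 → −20 °C; 1 M HCl work-up; then DBU (0.2 equiv), CH2Cl2, rt
Reagents that add atoms: methyllithium, [Li]C
Why: Silyl-chloride-accelerated conjugate addition of the Gilman cuprate should deliver methyl to C1 anti to the C6 silyloxy group, which allylic strain against the C4 carbonyl holds pseudoaxial over one face of the enone, and after hydrolysis of 15 base equilibration at C5 should favour the trans-fused ketone, in which C2, C4 and the silyloxy group are all equatorial on ring B whereas the cis epimer must place C4 or the silyloxy group axial.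

**Step 10**
Reactants: 16 (3aR,8S,8aS)-8-[(tert-butyldimethylsilyl)oxy]-3a,6-dimethyl-3,3a,4,7,8,8a-hexahydroazulen-1(2H)-one
Product: 17 (3R,3aS,4S,8aR)-4-[(tert-butyldimethylsilyl)oxy]-6,8a-dimethyl-3-(propan-2-yl)-1,2,3,3a,4,5,8,8a-octahydroazulen-3-ol
Conditions: iPrMgCl, CeCl3 (anhydrous), THF, −78 → 0 °C
Reagents that add atoms: isopropylmagnesium chloride, CC(C)[Mg]Cl
Why: The weakly basic organocerium reagent iPrCeCl2 adds to the enolisable ketone without epimerising C5, and should attack the C4 carbonyl from the face of H5, anti to the pseudoaxial angular methyl that lies 1,3 to C4, placing the hydroxyl cis to the methyl.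

**Step 11**
Reactants: 17 (3R,3aS,4S,8aR)-4-[(tert-butyldimethylsilyl)oxy]-6,8a-dimethyl-3-(propan-2-yl)-1,2,3,3a,4,5,8,8a-octahydroazulen-3-ol
Product: 18 (3R,3aS,4S,8aR)-6,8a-dimethyl-3-(propan-2-yl)-1,2,3,3a,4,5,8,8a-octahydroazulene-3,4-diol (jaeschkeanadiol)
Conditions: TBAF, THF, rt → 40 °C
Reagents that add atoms: none
Why: Fluoride-mediated cleavage of the secondary silyl ether, to which the tertiary alcohol and both alkenes are inert.

**Step 12**
Reactants: 18 (3R,3aS,4S,8aR)-6,8a-dimethyl-3-(propan-2-yl)-1,2,3,3a,4,5,8,8a-octahydroazulene-3,4-diol; 19 3,4-dimethoxybenzoyl chloride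
Product: 20 (3R,3aS,4S,8aR)-3-hydroxy-6,8a-dimethyl-3-(propan-2-yl)-1,2,3,3a,4,5,8,8a-octahydroazulen-4-yl 3,4-dimethoxybenzoate
Conditions: Et3N, DMAP (cat.), CH2Cl2, 0 °C → rt
Reagents that add atoms: none
Why: DMAP-catalysed acylation should select the secondary C6 hydroxyl over the hindered tertiary C4 hydroxyl, giving the target without touching any stereocentre.

**Compound list**

1 | ethyl glyoxylate | O=CC(=O)OCC | starting material
2 | isobutene | CC(C)=C | starting material
3 | ethyl (2S)-2-hydroxy-4-methylpent-4-enoate | O[C@H](C(=O)OCC)CC(C)=C | intermediate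
4 | ethyl (2S)-2-[(tert-butyldimethylsilyl)oxy]-4-methylpent-4-enoate | CC(C)(C)[Si](C)(C)O[C@H](C(=O)OCC)CC(C)=C | intermediate
5 | (2S)-2-[(tert-butyldimethylsilyl)oxy]-N-methoxy-N,4-dimethylpent-4-enamide | CC(C)(C)[Si](C)(C)O[C@H](C(=O)N(C)OC)CC(C)=C | intermediate
6 | 2,3-dibromopropene | C=C(Br)CBr | starting material
7 | 2-bromopenta-1,4-diene | C=CCC(Br)=C | intermediate
8 | penta-1,4-dien-2-ylmagnesium bromide | C=CCC(=C)[Mg]Br | intermediate
9 | (4S)-4-[(tert-butyldimethylsilyl)oxy]-2-methyl-6-methylidenenona-1,8-dien-5-one | CC(C)(C)[Si](C)(C)O[C@H](C(=O)C(=C)CC=C)CC(C)=C | intermediate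
10 | (7S)-7-[(tert-butyldimethylsilyl)oxy]-5-methyl-2-methylidenecyclohept-4-en-1-one | CC(C)(C)[Si](C)(C)O[C@H]1CC(C)=CCC(=C)C1=O | intermediate
11 | bromomagnesium (7S)-7-[(tert-butyldimethylsilyl)oxy]-1-ethynyl-5-methyl-2-methylidenecyclohept-4-en-1-olate (both C1 epimers) | CC(C)(C)[Si](C)(C)O[C@H]1CC(C)=CCC(=C)C1(C#C)O[Mg]Br | intermediate
12 | (7S)-7-[(tert-butyldimethylsilyl)oxy]-1-ethynyl-5-methyl-2-methylidenecyclohept-4-en-1-yl 2,2-dimethylpropanoate (both C1 epimers) | CC(C)(C)[Si](C)(C)O[C@H]1CC(C)=CCC(=C)C1(C#C)OC(=O)C(C)(C)C | intermediate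
13 | (8S)-8-[(tert-butyldimethylsilyl)oxy]-6-methyl-3,4,7,8-tetrahydroazulen-1-yl 2,2-dimethylpropanoate | CC(C)(C)[Si](C)(C)O[C@H]1CC(C)=CCC2=C1C(OC(=O)C(C)(C)C)=CC2 | intermediate
14 | (8S)-8-[(tert-butyldimethylsilyl)oxy]-6-methyl-3,4,7,8-tetrahydroazulen-1(2H)-one | CC(C)(C)[Si](C)(C)O[C@H]1CC(C)=CCC2=C1C(=O)CC2 | intermediate
15 | tert-butyl{[(3aR,8S)-3a,6-dimethyl-1-(trimethylsilyloxy)-2,3,3a,4,7,8-hexahydroazulen-8-yl]oxy}dimethylsilane | CC(C)(C)[Si](C)(C)O[C@H]1CC(C)=CC[C@@]2(C)CCC(O[Si](C)(C)C)=C12 | intermediate
16 | (3aR,8S,8aS)-8-[(tert-butyldimethylsilyl)oxy]-3a,6-dimethyl-3,3a,4,7,8,8a-hexahydroazulen-1(2H)-one | CC(C)(C)[Si](C)(C)O[C@H]1CC(C)=CC[C@@]2(C)CCC(=O)[C@H]12 | intermediate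
17 | (3R,3aS,4S,8aR)-4-[(tert-butyldimethylsilyl)oxy]-6,8a-dimethyl-3-(propan-2-yl)-1,2,3,3a,4,5,8,8a-octahydroazulen-3-ol | CC(C)(C)[Si](C)(C)O[C@H]1CC(C)=CC[C@@]2(C)CC[C@@](O)(C(C)C)[C@H]12 | intermediate
18 | (3R,3aS,4S,8aR)-6,8a-dimethyl-3-(propan-2-yl)-1,2,3,3a,4,5,8,8a-octahydroazulene-3,4-diol | O[C@H]1CC(C)=CC[C@@]2(C)CC[C@@](O)(C(C)C)[C@H]12 | intermediate
19 | 3,4-dimethoxybenzoyl chloride | COc1ccc(C(=O)Cl)cc1OC | starting material
20 | (3R,3aS,4S,8aR)-3-hydroxy-6,8a-dimethyl-3-(propan-2-yl)-1,2,3,3a,4,5,8,8a-octahydroazulen-4-yl 3,4-dimethoxybenzoate | COc1ccc(C(=O)O[C@H]2CC(C)=CC[C@@]3(C)CC[C@@](O)(C(C)C)[C@H]23)cc1OC | target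

**Step count**

Total steps: 12. Longest linear sequence: 11 (steps 1–3 and 5–12; step 4 is a one-step side branch).

**Steps most likely to fail**

Step 9. The tetrasubstituted enone may react sluggishly with the cuprate, the methyl may be delivered with poor facial selectivity, or the β-silyloxy enolate may lose silanolate by elimination during the C5 equilibration. The fallback sets out from 14 and keeps the anti-to-silyloxy approach but transfers a CH2 instead of a methyl. Corey–Chaykovsky cyclopropanation of 14 with dimethylsulfoxonium methylide (Me3S(O)I, NaH, DMSO, 50 °C) should give the tricyclic cyclopropyl ketone F1, with the CH2 bridging C1 and C5 on the face opposite the silyloxy group. Reductive opening with SmI2 (THF–DMPU, tBuOH, 0 °C) should cleave the C5–CH2 bond, the one aligned with the ketyl π system, turning the bridge into the C1 methyl. Protonation and the same DBU equilibration return the route to 16.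

Step 6. Under metathesis conditions or on isolation, the exocyclic methylidene of 10 may migrate into the ring to give the conjugated dienone, or the α-methylidene ketone may dimerise by hetero-Diels–Alder reaction. The fallback sets out from 9 and never forms 10. Addition of LiC≡CSiMe3 (THF, −78 °C) with in-flask pivaloylation should give the acyclic silylalkynyl pivalate F2. Ring-closing metathesis with the second-generation Grubbs catalyst, to which the silyl-capped alkyne is inert, should give the cycloheptene F3. Removal of the alkynyl silyl group (K2CO3, MeOH, 0 °C) returns the route to 12.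

Step 8. The tertiary, doubly activated pivalate may ionise and eliminate to enynes, or a 1,3-acyloxy shift to an allenyl ester may outrun the 1,2-shift and ring closure. The fallback sets out from 10 and forms the same C2–C3 bond by a proton-triggered electrocyclisation instead of a gold-triggered one. Addition of 1-ethoxyvinyllithium (ethyl vinyl ether, tBuLi, THF, −78 °C) should give the ethoxydienyl carbinol F4. Treatment with the sulfonic acid resin Amberlyst 15 in CH2Cl2 at rt ionises the tertiary alcohol to a 2-ethoxypentadienyl cation, which undergoes a dehydrative Nazarov-type 4π closure. Hydrolysis of the resulting enol ether returns the route to 14.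

**Further compounds**

F1 | step 9 | (8S)-8-[(tert-butyldimethylsilyl)oxy]-6-methyl-3,4,7,8-tetrahydro-3a,8a-methanoazulen-1(2H)-one, CH2 bridge anti to the silyloxy group | CC(C)(C)[Si](C)(C)O[C@H]1CC(C)=CC[C@@]2(C3)CCC(=O)[C@@]123
F2 | step 6 | (4S)-4-[(tert-butyldimethylsilyl)oxy]-2-methyl-6-methylidene-5-[(trimethylsilyl)ethynyl]nona-1,8-dien-5-yl 2,2-dimethylpropanoate (both C5 epimers) | CC(C)(C)[Si](C)(C)O[C@H](C(C#C[Si](C)(C)C)(OC(=O)C(C)(C)C)C(=C)CC=C)CC(C)=C
F3 | step 6 | (7S)-7-[(tert-butyldimethylsilyl)oxy]-5-methyl-2-methylidene-1-[(trimethylsilyl)ethynyl]cyclohept-4-en-1-yl 2,2-dimethylpropanoate (both C1 epimers) | CC(C)(C)[Si](C)(C)O[C@H]1CC(C)=CCC(=C)C1(C#C[Si](C)(C)C)OC(=O)C(C)(C)C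
F4 | step 8 | (7S)-7-[(tert-butyldimethylsilyl)oxy]-1-(1-ethoxyethenyl)-5-methyl-2-methylidenecyclohept-4-en-1-ol (both C1 epimers) | CC(C)(C)[Si](C)(C)O[C@H]1CC(C)=CCC(=C)C1(O)C(=C)OCC
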